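**Retrosynthetic overview**

1. Target 33 ⇐ bis-allyl ether 32 (deallylation of the catechol only).
2. 32 ⇐ cis-fused hydroxy-triketone 30. The C1–C8 bond is made by a 1,2-shift of the CMe2 carbon onto the aroyl-bearing carbon, which PhI(OAc)2 turns into an enolonium equivalent; both carbons are α-carbons of ketones and would normally both be nucleophilic.
3. 30 ⇐ hydroxy-dione 26 by C-prenylation and γ-aroylation with ester 13; 26 ⇐ cyclopentanone 22 by diketene annulation.
4. 22 ⇐ (R)-2,2-dimethyl-3-prenylcyclopentanone 20 + (S)-lavandulyl iodide 10; 20 ⇐ 2-methylcyclopent-2-enone (asymmetric conjugate addition/methylation, alkene isomerisation); 10 ⇐ Evans deconjugative prenylation.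
5. Ring order: commercial five-membered ring → annulated cyclohexane-1,3-dione ring → ring expansion of the five-membered ring into the bridged cyclohexanone (bicyclo[3.3.1]nonane formed last).

Assumption: the chiral ligand in step 6 is used in whichever enantiomeric form gives the (3S) adduct 19 (the antipode gives the enantiomer); bicyclic compounds are numbered C1 (aroyl bridgehead), C2–C4, C5 (lavandulyl bridgehead), C6, C7 (CH-prenyl), C8 (CMe2), C9 (bridging C=O).

**Route**

Step 1
Reactants: 1 (S)-4-benzyl-1,3-oxazolidin-2-one; 2 3-methylbut-2-enoyl chloride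
Product: 4 (S)-4-benzyl-3-(3-methylbut-2-enoyl)-1,3-oxazolidin-2-one, via lithium oxazolidinide 3 (not isolated)
Conditions: n-BuLi, THF, −78 °C; then 2, −78 → 0 °C
Reagents that add atoms: 3-methylbut-2-enoyl chloride (2), CC(C)=CC(=O)Cl
Why: N-acylation of the lithiated Evans auxiliary by an acid chloride is a standard imide formation that leaves the trisubstituted alkene and the auxiliary stereocentre untouched.

Step 2
Reactants: 4; 5 1-bromo-3-methylbut-2-ene (prenyl bromide)
Product: 7 (S)-4-benzyl-3-[(2S)-5-methyl-2-(prop-1-en-2-yl)hex-4-enoyl]-1,3-oxazolidin-2-one, via sodium dienolate 6 (not isolated)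
Conditions: NaN(SiMe3)2, THF, −78 °C; then 5, −78 → −40 °C
Reagents that add atoms: 1-bromo-3-methylbut-2-ene (5), CC(C)=CCBr
Why: Evans asymmetric alkylation in its deconjugative form: γ-deprotonation gives the chelated (Z)-dienolate 6, which is alkylated at the α-carbon on the face opposite the benzyl group, setting the (2S) centre of the lavandulyl unit and leaving the isopropenyl group out of conjugation.

Step 3
Reactants: 7
Product: 8 (S)-lavandulol [(2S)-5-methyl-2-(prop-1-en-2-yl)hex-4-en-1-ol]
Conditions: LiBH4, MeOH (1 equiv), Et2O, 0 °C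
Reagents that add atoms: none
Why: Hydride reduction of the exocyclic imide carbonyl (reductive auxiliary cleavage) releases the primary alcohol without epimerising the α-centre or touching the isolated alkenes, and returns the auxiliary.

Step 4
Reactants: 8; 9 iodine
Product: 10 (S)-lavandulyl iodide [(3S)-3-(iodomethyl)-2,6-dimethylhepta-1,5-diene]
Conditions: I2, PPh3, imidazole, CH2Cl2, 0 → 22 °C
Reagents that add atoms: iodine (9), II
Why: Appel-type iodination (Garegg–Samuelsson conditions) replaces the primary hydroxyl by SN2 at CH2, so the adjacent stereocentre is not involved.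

Step 5
Reactants: 11 methyl 3,4-dihydroxybenzoate; 12 allyl bromide
Product: 13 methyl 3,4-bis(allyloxy)benzoate
Conditions: K2CO3, acetone, 56 °C
Reagents that add atoms: allyl bromide (12), C=CCBr
Why: Williamson etherification of both phenols gives a catechol protection that survives amide bases, KOH/MeOH and PhI(OAc)2 and is removed at the end under neutral conditions.

Step 6
Reactants: 14 2-methylcyclopent-2-en-1-one; 15 4-bromo-2-methylbut-1-ene; 16 iodomethane
Product: 19 (3S)-2,2-dimethyl-3-(3-methylbut-3-en-1-yl)cyclopentan-1-one, via Grignard reagent 17 (not isolated), via magnesium enolate 18 (not isolated)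
Conditions: 15, Mg, Et2O; then 14, Cu(OTf)2 (3 mol%), chiral C2-symmetric imidazolinium salt (carbene ligand precursor, 4 mol%), Et2O, −30 °C; then MeI, DMPU, −30 → 20 °C
Reagents that add atoms: 4-bromo-2-methylbut-1-ene (15), C=C(C)CCBr; iodomethane (16), CI
Why: Copper-catalysed asymmetric conjugate addition of a non-allylic Grignard reagent to the α-methyl enone sets the ring stereocentre (future C7) through enantioface selection by the chiral carbene–copper complex, and the regiodefined magnesium enolate 18 is C-methylated in the same flask to give the gem-dimethyl carbon, the 3-methylbut-3-enyl group serving as a prenyl surrogate because prenyl organometallics add with allylic transposition.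

Step 7
Reactants: 19
Product: 20 (3R)-2,2-dimethyl-3-(3-methylbut-2-en-1-yl)cyclopentan-1-one
Conditions: Co(salen)Cl (salen = N,N'-bis(3,5-di-tert-butylsalicylidene)ethane-1,2-diaminate, 2 mol%), PhSiH3 (4 mol%), benzene, 22 °C
Reagents that add atoms: none
Why: Cobalt-hydride hydrogen-atom-transfer alkene isomerisation moves the 1,1-disubstituted alkene one position to the more stable trisubstituted prenyl alkene and stops there, leaving ketone and stereocentre unchanged (the descriptor changes from S to R only through the priority rules).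

Step 8
Reactants: 20; 10 (S)-lavandulyl iodide
Product: 22 (3S,5RS)-2,2-dimethyl-3-(3-methylbut-2-en-1-yl)-5-[(2R)-5-methyl-2-(prop-1-en-2-yl)hex-4-en-1-yl]cyclopentan-1-one, via lithium enolate 21 (not isolated)
Conditions: LiN(iPr)2 (LDA), THF, −78 °C; then 10, HMPA, −78 → −20 °C
Reagents that add atoms: (S)-lavandulyl iodide (10), C=C(C)[C@H](CC=C(C)C)CI
Why: Kinetic enolate alkylation: only C5 is enolisable because C2 is quaternary, so the single enolate 21 displaces the primary iodide by SN2; the lavandulyl stereocentre is carried in unchanged and the C5 epimer mixture is erased in step 9.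

Step 9
Reactants: 22; 23 diketene (4-methyleneoxetan-2-one)
Product: 26 (2S,3aS,7aS)-3a-hydroxy-3,3-dimethyl-2-(3-methylbut-2-en-1-yl)-7a-[(2R)-5-methyl-2-(prop-1-en-2-yl)hex-4-en-1-yl]hexahydro-1H-indene-5,7(4H,6H)-dione, via lithium enolate 24 (not isolated), via acetoacetyl enolate 25 (not isolated)
Conditions: lithium 2,2,6,6-tetramethylpiperidide (LiTMP), THF, −78 → 0 °C; then 23, −78 → −30 °C; aq. HCl
Reagents that add atoms: diketene (23), C=C1CC(=O)O1
Why: Diketene annulation: the tetrasubstituted enolate 24 is C-acylated on the face anti to the ring prenyl group (setting the quaternary carbon with lavandulyl cis to prenyl), and the terminal enolate 25 released by lactone opening closes by intramolecular aldol addition onto the cyclopentanone carbonyl, which can only give the cis-fused hydroxy-dione.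

Step 10
Reactants: 26; 27 3-methylbut-2-en-1-yl acetate (prenyl acetate)
Product: 28 (2S,3aS,7aS)-3a,5-dihydroxy-3,3-dimethyl-2,6-bis(3-methylbut-2-en-1-yl)-7a-[(2R)-5-methyl-2-(prop-1-en-2-yl)hex-4-en-1-yl]-1,2,3,3a,4,7a-hexahydro-7H-inden-7-one (enol form of the 6-prenyl-5,7-dione)
Conditions: 27, Pd(PPh3)4 (5 mol%), DBU, THF, 40 °C
Reagents that add atoms: prenyl acetate (27), CC(C)=CCOC(C)=O
Why: Tsuji–Trost allylation: the soft 1,3-dione enolate attacks the unsubstituted terminus of the 1,1-dimethylallyl complex formed from prenyl acetate and zerovalent palladium, giving linear C-prenylation (reversible O-allylation funnels to carbon) while the dione anion protects the tertiary aldol from retro-aldol cleavage.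

Step 11
Reactants: 28; 13 methyl 3,4-bis(allyloxy)benzoate
Product: 30 (2S,3aS,7aS,4RS)-4-[3,4-bis(allyloxy)benzoyl]-3a,5-dihydroxy-3,3-dimethyl-2,6-bis(3-methylbut-2-en-1-yl)-7a-[(2R)-5-methyl-2-(prop-1-en-2-yl)hex-4-en-1-yl]-1,2,3,3a,4,7a-hexahydro-7H-inden-7-one, via trilithium trianion 29 (not isolated)
Conditions: LiN(iPr)2 (4.5 equiv), THF, −78 → 0 °C; then 13, −78 → −30 °C; AcOH, −78 °C; used crude
Reagents that add atoms: methyl 3,4-bis(allyloxy)benzoate (13), COC(=O)c1ccc(OCC=C)c(OCC=C)c1
Why: Hauser–Harris-type γ-acylation of a 1,3-dione polyanion: after alkoxide and dione enolate have formed, a third deprotonation at C4 gives trianion 29 (a Fráter–Seebach-like β-oxido enolate that does not eliminate at low temperature), whose most nucleophilic carbon C4 attacks the non-enolisable ester in a Claisen-type acylation.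

Step 12
Reactants: 30
Product: 32 (1S,5R,7S)-1-[3,4-bis(allyloxy)benzoyl]-2-hydroxy-8,8-dimethyl-3,7-bis(3-methylbut-2-en-1-yl)-5-[(2R)-5-methyl-2-(prop-1-en-2-yl)hex-4-en-1-yl]bicyclo[3.3.1]non-2-ene-4,9-dione, via iodanyl enolate 31 (not isolated)
Conditions: PhI(OAc)2 (1.2 equiv), KOH, MeOH, −20 → 0 °C; then aq. HCl
Reagents that add atoms: none
Why: Proposed new method: trivalent-iodine oxidation of the C4 enolate (flanked by the aroyl and C5 carbonyls) gives iodanyl species 31, an enolonium equivalent in which the normally nucleophilic C4 is electrophilic, and loss of iodobenzene is coupled to a semipinacol 1,2-shift of the electron-rich CMe2 carbon (the former ketone α-carbon, exocyclic to the six-membered ring and anti to the departing iodine, whereas the acyl-substituted ring bond to C7a is misaligned and electron-poor) from the carbinol carbon to C4 while the carbinol collapses to the bridging ketone, so that the C1–C8 bond, both adjacent quaternary carbons and both bridgehead configurations (dictated by the cis ring fusion) arise in one event; the closest known reactions are the PhI(OAc)2/KOH/MeOH oxidative ring expansion of annulated 5-hydroxycyclohexane-1,3-diones to bicyclo[3.3.1]nonane-2,4,9-triones and semipinacol shifts of α-hydroxy ketones bearing an α'-leaving group.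

Step 13
Reactants: 32
Product: 33 (1S,5R,7S)-1-(3,4-dihydroxybenzoyl)-2-hydroxy-8,8-dimethyl-3,7-bis(3-methylbut-2-en-1-yl)-5-[(2R)-5-methyl-2-(prop-1-en-2-yl)hex-4-en-1-yl]bicyclo[3.3.1]non-2-ene-4,9-dione (CNP0425478.2)
Conditions: Pd(PPh3)4 (10 mol%), morpholine (10 equiv), THF, 22 °C
Reagents that add atoms: none
Why: Deallylation by zerovalent palladium (Tsuji–Trost allyl transfer to excess morpholine, which outcompetes the hindered C3 enol) cleaves only the two aryl allyl ethers and leaves prenyl, lavandulyl, enol and all stereocentres intact.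

**Compound list**

1 | (S)-4-benzyl-1,3-oxazolidin-2-one | O=C1N[C@@H](Cc2ccccc2)CO1 | starting material
2 | 3-methylbut-2-enoyl chloride | CC(C)=CC(=O)Cl | starting material
3 | lithium (S)-4-benzyl-2-oxo-1,3-oxazolidin-3-ide | [Li+].O=C1[N-][C@@H](Cc2ccccc2)CO1 | intermediate (not isolated)
4 | (S)-4-benzyl-3-(3-methylbut-2-enoyl)-1,3-oxazolidin-2-one | CC(C)=CC(=O)N1C(=O)OC[C@@H]1Cc1ccccc1 | intermediate
5 | 1-bromo-3-methylbut-2-ene (prenyl bromide) | CC(C)=CCBr | starting material
6 | sodium (Z)-dienolate of 4 | [Na+].[O-]/C(=C\C(C)=C)N1C(=O)OC[C@@H]1Cc1ccccc1 | intermediate (not isolated)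
7 | (S)-4-benzyl-3-[(2S)-5-methyl-2-(prop-1-en-2-yl)hex-4-enoyl]-1,3-oxazolidin-2-one | C=C(C)[C@H](CC=C(C)C)C(=O)N1C(=O)OC[C@@H]1Cc1ccccc1 | intermediate
8 | (S)-lavandulol, (2S)-5-methyl-2-(prop-1-en-2-yl)hex-4-en-1-ol | C=C(C)[C@H](CC=C(C)C)CO | intermediate
9 | iodine | II | starting material
10 | (S)-lavandulyl iodide, (3S)-3-(iodomethyl)-2,6-dimethylhepta-1,5-diene | C=C(C)[C@H](CC=C(C)C)CI | intermediate
11 | methyl 3,4-dihydroxybenzoate | COC(=O)c1ccc(O)c(O)c1 | starting material
12 | allyl bromide | C=CCBr | starting material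
13 | methyl 3,4-bis(allyloxy)benzoate | COC(=O)c1ccc(OCC=C)c(OCC=C)c1 | intermediate
14 | 2-methylcyclopent-2-en-1-one | CC1=CCCC1=O | starting material
15 | 4-bromo-2-methylbut-1-ene | C=C(C)CCBr | starting material
16 | iodomethane | CI | starting material
17 | (3-methylbut-3-en-1-yl)magnesium bromide | C=C(C)CC[Mg]Br | intermediate (not isolated)
18 | bromomagnesium (3S)-2-methyl-3-(3-methylbut-3-en-1-yl)cyclopent-1-en-1-olate | Br[Mg]OC1=C(C)[C@@H](CCC(C)=C)CC1 | intermediate (not isolated)
19 | (3S)-2,2-dimethyl-3-(3-methylbut-3-en-1-yl)cyclopentan-1-one | O=C1CC[C@H](CCC(C)=C)C1(C)C | intermediate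
20 | (3R)-2,2-dimethyl-3-(3-methylbut-2-en-1-yl)cyclopentan-1-one | O=C1CC[C@H](CC=C(C)C)C1(C)C | intermediate
21 | lithium enolate of 20 (C1=C5) | [Li]OC1=CC[C@H](CC=C(C)C)C1(C)C | intermediate (not isolated)
22 | (3S,5RS)-2,2-dimethyl-3-(3-methylbut-2-en-1-yl)-5-[(2R)-5-methyl-2-(prop-1-en-2-yl)hex-4-en-1-yl]cyclopentan-1-one | O=C1C(C[C@@H](CC=C(C)C)C(C)=C)C[C@H](CC=C(C)C)C1(C)C | intermediate
23 | diketene (4-methyleneoxetan-2-one) | C=C1CC(=O)O1 | starting material
24 | tetrasubstituted lithium enolate of 22 | [Li]OC1=C(C[C@@H](CC=C(C)C)C(C)=C)C[C@H](CC=C(C)C)C1(C)C | intermediate (not isolated)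
25 | terminal lithium enolate of the 5-acetoacetyl-5-lavandulyl-2,2-dimethyl-3-prenylcyclopentanone (acyl trans to prenyl) | C=C(C)[C@H](CC=C(C)C)C[C@]1(C(=O)CC(=C)O[Li])C[C@H](CC=C(C)C)C(C)(C)C1=O | intermediate (not isolated)
26 | (2S,3aS,7aS)-3a-hydroxy-3,3-dimethyl-2-prenyl-7a-[(R)-lavandulyl]hexahydro-1H-indene-5,7(4H,6H)-dione; cis-fused, with OH, lavandulyl and C2-prenyl on one face of the five-membered ring | C=C(C)[C@H](CC=C(C)C)C[C@]12C[C@H](CC=C(C)C)C(C)(C)[C@@]1(O)CC(=O)CC2=O | intermediate
27 | 3-methylbut-2-en-1-yl acetate (prenyl acetate) | CC(C)=CCOC(C)=O | starting material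
28 | 6-prenyl derivative of 26, drawn as the C5 enol | C=C(C)[C@H](CC=C(C)C)C[C@]12C[C@H](CC=C(C)C)C(C)(C)[C@@]1(O)CC(O)=C(CC=C(C)C)C2=O | intermediate
29 | trilithium trianion of 28 (alkoxide plus C4–C7 dienolate) | C=C(C)[C@H](CC=C(C)C)C[C@]12C[C@H](CC=C(C)C)C(C)(C)[C@@]1(O[Li])C=C(O[Li])C(CC=C(C)C)=C2O[Li] | intermediate (not isolated)
30 | 4-[3,4-bis(allyloxy)benzoyl] derivative of 28 (C4 epimers/enol tautomers) | C=C(C)[C@H](CC=C(C)C)C[C@]12C[C@H](CC=C(C)C)C(C)(C)[C@@]1(O)C(C(=O)c3ccc(OCC=C)c(OCC=C)c3)C(O)=C(CC=C(C)C)C2=O | intermediate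
31 | C4-[methoxy(phenyl)-λ3-iodanyl] derivative of 30 (or its O-bound enolate isomer) | C=C(C)[C@H](CC=C(C)C)C[C@]12C[C@H](CC=C(C)C)C(C)(C)[C@@]1(O)C(I(OC)c4ccccc4)(C(=O)c3ccc(OCC=C)c(OCC=C)c3)C(O)=C(CC=C(C)C)C2=O | intermediate (not isolated)
32 | (1S,5R,7S)-1-[3,4-bis(allyloxy)benzoyl]-2-hydroxy-8,8-dimethyl-3,7-diprenyl-5-[(R)-lavandulyl]bicyclo[3.3.1]non-2-ene-4,9-dione | C=C(C)[C@H](CC=C(C)C)C[C@]12C[C@H](CC=C(C)C)C(C)(C)[C@](C(=O)c3ccc(OCC=C)c(OCC=C)c3)(C1=O)C(O)=C(CC=C(C)C)C2=O | intermediate
33 | CNP0425478.2, (1S,5R,7S)-1-(3,4-dihydroxybenzoyl)-2-hydroxy-8,8-dimethyl-3,7-diprenyl-5-[(R)-lavandulyl]bicyclo[3.3.1]non-2-ene-4,9-dione | C=C(C)[C@H](CC=C(C)C)C[C@]12C[C@H](CC=C(C)C)C(C)(C)[C@](C(=O)c3ccc(O)c(O)c3)(C1=O)C(O)=C(CC=C(C)C)C2=O | target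

**Step count and risks**

Total step count: 13 (steps 1–4 lavandulyl iodide, step 5 aryl ester, steps 6–13 main chain).
Longest linear sequence: 10 steps (1–4, then 8–13); the main chain from 2-methylcyclopent-2-enone is 8 steps.

The three steps most likely to fail, in route order:

Step 8 (alkylation with a β-branched iodide whose β-hydrogen is allylic, so E2 to a diene competes). The fallback sets out from 20 and comes back at 22. Ketone 20 is condensed with N,N-dimethylhydrazine (cat. AcOH, EtOH, reflux) to the N,N-dimethylhydrazone F1. Its lithium azaenolate (LiN(iPr)2, THF, 0 °C) is far more nucleophilic and less prone to elimination than the ketone enolate, and is alkylated by 10 to the 5-lavandulyl hydrazone F2. Hydrolysis (aqueous CuCl2, THF) returns 22.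

Step 11 (acylation of a hindered trianion by an ester; the product is a dehydration-prone aldol). The fallback sets out from 28 and comes back at 30, replacing the acylation by aldol addition and oxidation. Ester 13 is reduced (iBu2AlH, CH2Cl2, −78 °C) to 3,4-bis(allyloxy)benzaldehyde F3. This adds to trianion 29 at −78 °C to give the benzylic carbinol F4. MnO2 (CH2Cl2, 22 °C) then oxidises only the benzylic alcohol to give 30.

Step 12 (the key shift onto a fully substituted, aroyl-bearing carbon; competing dehydration, methoxylation or epoxide formation). The fallback sets out from 28 and comes back at 32, changing the order so that the ring expansion precedes aroylation: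
- The same PhI(OAc)2/KOH/MeOH oxidation applied to 28 (unsubstituted migration terminus, a known type of ring expansion) gives the C1-unsubstituted bicyclic trione F5.
- Me3SiCHN2 gives the vinylogous methyl ester F6 (the isomer with the free ketone next to the bridgehead C–H; the other isomer is recycled by demethylation).
- Bridgehead lithiation (lithium 2,2,6,6-tetramethylpiperidide, THF, −78 °C) and addition to aldehyde F3 give the bridgehead carbinol F7.
- Dess–Martin oxidation gives the aroyl ketone F8.
- LiCl in DMSO at 120 °C cleaves the enol methyl ether to give 32.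

**Further compounds**

F1 | step 8 | N,N-dimethylhydrazone of 20 | CN(C)N=C1CC[C@H](CC=C(C)C)C1(C)C
F2 | step 8 | N,N-dimethylhydrazone of 22 | CN(C)N=C1C(C[C@@H](CC=C(C)C)C(C)=C)C[C@H](CC=C(C)C)C1(C)C
F3 | step 11 | 3,4-bis(allyloxy)benzaldehyde | O=Cc1ccc(OCC=C)c(OCC=C)c1
F4 | step 11 | 4-{[3,4-bis(allyloxy)phenyl](hydroxy)methyl} derivative of 28 (mixture of carbinol/C4 epimers) | C=C(C)[C@H](CC=C(C)C)C[C@]12C[C@H](CC=C(C)C)C(C)(C)[C@@]1(O)C(C(O)c3ccc(OCC=C)c(OCC=C)c3)C(O)=C(CC=C(C)C)C2=O
F5 | step 12 | 2-hydroxy-8,8-dimethyl-3,7-diprenyl-5-[(R)-lavandulyl]bicyclo[3.3.1]non-2-ene-4,9-dione with C1–H (ring skeleton and configuration as in 32) | C=C(C)[C@H](CC=C(C)C)C[C@]12C[C@H](CC=C(C)C)C(C)(C)[C@H](C1=O)C(O)=C(CC=C(C)C)C2=O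
F6 | step 12 | 4-O-methyl vinylogous ester of F5 (C2 ketone next to the bridgehead C1–H) | C=C(C)[C@H](CC=C(C)C)C[C@]12C[C@H](CC=C(C)C)C(C)(C)[C@H](C1=O)C(=O)C(CC=C(C)C)=C2OC
F7 | step 12 | C1-{[3,4-bis(allyloxy)phenyl](hydroxy)methyl} derivative of F6 (carbinol epimers) | C=C(C)[C@H](CC=C(C)C)C[C@]12C[C@H](CC=C(C)C)C(C)(C)[C@](C(O)c3ccc(OCC=C)c(OCC=C)c3)(C1=O)C(=O)C(CC=C(C)C)=C2OC
F8 | step 12 | C1-[3,4-bis(allyloxy)benzoyl] derivative of F6 (4-O-methyl ether of 32) | C=C(C)[C@H](CC=C(C)C)C[C@]12C[C@H](CC=C(C)C)C(C)(C)[C@](C(=O)c3ccc(OCC=C)c(OCC=C)c3)(C1=O)C(=O)C(CC=C(C)C)=C2OC
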